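**Retrosynthetic overview**

1. Target 15 consists of ring C (cyclohexene: C1 quaternary with CH3 and the styryl arm, C2 benzylic CH carrying the coumarin of rings A/B, C3=C4 olefin with CH3 on C4, C5 and C6 CH2) and a second coumarin (rings D/E) on the (E)-vinyl arm. The arm is cut at the aryl–vinyl bond (Heck; the vinyl group comes from a C1 aldehyde), and the C1 methyl is cut as an enolate methylation anti to the C2 aryl group.
2. Key disconnection: the C3=C4 double bond of ring C. Opened there, ring C is a 1,7-diene, 2-(1-arylallyl)-5-methylhex-5-enal, whose C1–C2 bond is the retron of an iridium/amine α-allylation of 5-methylhex-5-enal with a racemic aryl vinyl carbinol. Allylation and ring-closing metathesis are run in one flask, so two stereochemically undefined fragments give ring C with the benzylic centre set.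
3. Feature that makes this possible: C3 is an olefinic CH bonded only to benzylic C2, and C4 is an olefinic carbon bonded only to CH3 and C5. The two ends are therefore a vinyl group on a benzylic carbon and an isopropenyl group, and C1 next to C2 can sit at the aldehyde level (enamine donor). Once ring C is closed, the C2 aryl group can steer the C1 methylation.
4. Order of ring formation: rings A/B and D/E are bought as 5,7-dimethoxycoumarin and functionalised at C8; ring C is the only ring built (step 5).

Key step: step 5

Assumption 1 (regiochemistry): electrophiles attack 5,7-dimethoxycoumarin at C8, which is para to the 5-methoxy group, ortho to the 7-methoxy group and the ring oxygen, and less crowded than C6.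
Assumption 2 (sense of induction): (S)-L is taken to give the (R)-benzylic centre in step 5; if the sense is the opposite, (R)-L is used with no other change, and the configuration that A induces at C1 is immaterial because step 6 re-forms C1.
Abbreviations: L = 4-(5H-dibenzo[b,f]azepin-5-yl)dinaphtho[2,1-d:1',2'-f][1,3,2]dioxaphosphepine (BINOL-derived phosphoramidite–olefin ligand); A = 2-{bis[3,5-bis(trifluoromethyl)phenyl](trimethylsilyloxy)methyl}pyrrolidine; cod = cycloocta-1,5-diene; H2IMes = 1,3-dimesitylimidazolidin-2-ylidene.

**Route**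

Step 1
Reactants: 1 5,7-dimethoxy-2H-chromen-2-one (5,7-dimethoxycoumarin)
Product: 3 5,7-dimethoxy-2-oxo-2H-chromene-8-carbaldehyde, via iminium chloride 2 (not isolated)
Conditions: POCl3, DMF, 0 to 70 °C; then ice/H2O
Reagents that add atoms: N,N-dimethylformamide CN(C)C=O (formyl carbon); water O (formyl oxygen)
Why: Vilsmeier–Haack formylation (electrophilic aromatic substitution): the chloroiminium ion attacks C8, which is para to the 5-methoxy group, ortho to the 7-methoxy group and the ring oxygen and less crowded than C6, and water hydrolyses iminium salt 2 to the aldehyde.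

Step 2
Reactants: 3 5,7-dimethoxy-2-oxo-2H-chromene-8-carbaldehyde
Product: 4 rac-8-(1-hydroxyprop-2-en-1-yl)-5,7-dimethoxy-2H-chromen-2-one
Conditions: CH2=CHMgBr (1.1 equiv), THF, −78 °C; then H2O
Reagents that add atoms: vinylmagnesium bromide C=C[Mg]Br
Why: Grignard 1,2-addition: at −78 °C the aldehyde is far more electrophilic than the conjugated lactone, and the racemic carbinol is what step 5 needs because both of its enantiomers converge on one π-allyl complex.

Step 3
Reactants: 5 ethyl 5-oxohexanoate
Product: 6 ethyl 5-methylhex-5-enoate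
Conditions: Ph3PCH3Br, KOtBu, THF, 0 °C to rt
Reagents that add atoms: methyltriphenylphosphonium bromide C[P+](c1ccccc1)(c1ccccc1)c1ccccc1.[Br-]
Why: Wittig methylenation: the non-stabilised ylide converts the ketone into the 1,1-disubstituted olefin and leaves the ester alone.

Step 4
Reactants: 6 ethyl 5-methylhex-5-enoate
Product: 8 5-methylhex-5-enal, via aluminium hemiacetal 7 (not isolated)
Conditions: i-Bu2AlH (1.05 equiv), CH2Cl2, −78 °C; then aq. potassium sodium tartrate
Reagents that add atoms: none
Why: Partial reduction of an ester with i-Bu2AlH: hemiacetal 7 is stable at −78 °C and collapses to the aldehyde only on aqueous work-up, so over-reduction is avoided.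

Step 5
Reactants: 4 rac-8-(1-hydroxyprop-2-en-1-yl)-5,7-dimethoxy-2H-chromen-2-one; 8 5-methylhex-5-enal (2 equiv)
Product: 10 (1R,2R)-2-(5,7-dimethoxy-2-oxo-2H-chromen-8-yl)-4-methylcyclohex-3-ene-1-carbaldehyde, via open-chain allylation aldehyde 9 (not isolated)
Conditions: stage 1: [Ir(cod)Cl]2 (3 mol%), (S)-L (12 mol%), (S)-A (15 mol%), ZnBr2 (7.5 mol%), ClCH2CH2Cl, 25 °C; stage 2, same flask: TsOH·H2O (20 mol%), second-generation Hoveyda–Grubbs catalyst (H2IMes)Cl2Ru(=CH-C6H4-2-O-i-Pr) (5 mol%), 45 °C
Reagents that add atoms: none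
Why: In stage 1 the monovalent iridium complex of L ionises both enantiomers of 4 (ZnBr2 assists loss of hydroxide) to one trivalent iridium π-allyl species, and the enamine formed from 8 and A attacks its aryl-bearing terminus to give the branched aldehyde 9, whereupon in stage 2 the ruthenium alkylidene loads onto the new vinyl group, forms a ruthenacyclobutane with the 1,1-disubstituted olefin and releases ethylene, creating the C3=C4 bond of ring C. The closest known reaction types are the iridium/amine α-allylation of linear aldehydes with 2,6-dialkoxyaryl vinyl carbinols, the ring-closing metathesis of the resulting 2-(1-arylallyl)-5-methylhex-5-enals to 2-aryl-4-methylcyclohex-3-ene-1-carbaldehydes, and iridium allylic substitution followed by ruthenium metathesis in one flask. Ring C is closed by ring-closing olefin metathesis of a 1,7-diene, the new double bond being endocyclic in a six-membered ring and the closure being driven by escape of ethylene. C2 is controlled by the ligand L on iridium, which fixes the face of the π-allyl that is attacked, and C1 by the amine A, which shields one face of the enamine; C1 is provisional because step 6 re-forms it. The step needs branched instead of linear allylation, secured by the electron-rich aryl group on the allyl terminus together with the iridium catalyst, and metathesis at the vinyl and isopropenyl groups only, secured because the pyranone olefin of ring B is endocyclic, conjugated and electron-poor and is left alone by ruthenium alkylidenes. The acid added in stage 2 turns the amine and any enamine into ammonium salts, which cannot convert the ruthenium alkylidene into an inert aminocarbene.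

Step 6
Reactants: 10 (1R,2R)-2-(5,7-dimethoxy-2-oxo-2H-chromen-8-yl)-4-methylcyclohex-3-ene-1-carbaldehyde
Product: 12 (1S,2S)-2-(5,7-dimethoxy-2-oxo-2H-chromen-8-yl)-1,4-dimethylcyclohex-3-ene-1-carbaldehyde, via potassium enolate 11 (not isolated)
Conditions: KN(SiMe3)2 (1.1 equiv), THF, −78 °C; MeI, −78 to −30 °C
Reagents that add atoms: iodomethane CI
Why: C-alkylation of an aldehyde enolate: allylic 1,3-strain holds the C2 aryl group pseudoaxial on the exocyclic enolate, so iodomethane should enter from the opposite face and place the new methyl trans to the aryl group (formyl cis), which fixes quaternary C1 whatever the C1 configuration of 10 was; the C2 descriptor changes from R to S only because the CIP priorities change.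

Step 7
Reactants: 12 (1S,2S)-2-(5,7-dimethoxy-2-oxo-2H-chromen-8-yl)-1,4-dimethylcyclohex-3-ene-1-carbaldehyde
Product: 13 8-[(1R,6R)-6-ethenyl-3,6-dimethylcyclohex-2-en-1-yl]-5,7-dimethoxy-2H-chromen-2-one
Conditions: Ph3PCH3Br, KOtBu, THF, 0 °C to rt
Reagents that add atoms: methyltriphenylphosphonium bromide C[P+](c1ccccc1)(c1ccccc1)c1ccccc1.[Br-]
Why: Wittig methylenation: the small ylide still reaches the neopentyl aldehyde, which cannot epimerise because C1 is quaternary, and the aldehyde should consume the ylide faster than the lactone could.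

Step 8
Reactants: 1 5,7-dimethoxy-2H-chromen-2-one
Product: 14 8-iodo-5,7-dimethoxy-2H-chromen-2-one
Conditions: N-iodosuccinimide, CF3CO2H (cat.), MeCN, 0 °C to rt
Reagents that add atoms: N-iodosuccinimide O=C1CCC(=O)N1I
Why: Electrophilic aromatic iodination: the iodonium equivalent enters C8 for the same electronic and steric reasons as in step 1, and the electron-poor pyranone ring is not attacked.

Step 9
Reactants: 13 8-[(1R,6R)-6-ethenyl-3,6-dimethylcyclohex-2-en-1-yl]-5,7-dimethoxy-2H-chromen-2-one; 14 8-iodo-5,7-dimethoxy-2H-chromen-2-one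
Product: 15 8-[(E)-2-[(1R,2R)-2-(5,7-dimethoxy-2-oxo-2H-chromen-8-yl)-1,4-dimethylcyclohex-3-en-1-yl]ethenyl]-5,7-dimethoxy-2H-chromen-2-one (target)
Conditions: Pd(OAc)2 (10 mol%), n-Bu4NCl, NaHCO3, DMF, 90 °C
Reagents that add atoms: none
Why: Heck reaction: zerovalent palladium formed in situ inserts into the C–I bond of 14, the aryl group is delivered to the terminal carbon of the only monosubstituted olefin, and since the other neighbour of the palladium-bearing carbon is quaternary the single possible β-hydride elimination should give the (E)-styryl double bond without touching C1 or C2.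

**Compound list**

1 | 5,7-dimethoxy-2H-chromen-2-one (5,7-dimethoxycoumarin) | COc1cc(OC)c2ccc(=O)oc2c1 | starting material
2 | N-[(5,7-dimethoxy-2-oxo-2H-chromen-8-yl)methylidene]-N-methylmethanaminium chloride | C[N+](C)=Cc1c(OC)cc(OC)c2ccc(=O)oc12.[Cl-] | intermediate
3 | 5,7-dimethoxy-2-oxo-2H-chromene-8-carbaldehyde | O=Cc1c(OC)cc(OC)c2ccc(=O)oc12 | intermediate
4 | rac-8-(1-hydroxyprop-2-en-1-yl)-5,7-dimethoxy-2H-chromen-2-one | C=CC(O)c1c(OC)cc(OC)c2ccc(=O)oc12 | intermediate
5 | ethyl 5-oxohexanoate | CCOC(=O)CCCC(C)=O | starting material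
6 | ethyl 5-methylhex-5-enoate | CCOC(=O)CCCC(C)=C | intermediate
7 | [(1-ethoxy-5-methylhex-5-en-1-yl)oxy]bis(2-methylpropyl)alumane | CCOC(CCCC(C)=C)O[Al](CC(C)C)CC(C)C | intermediate
8 | 5-methylhex-5-enal | O=CCCCC(C)=C | intermediate
9 | (2R)-2-[(1R)-1-(5,7-dimethoxy-2-oxo-2H-chromen-8-yl)prop-2-en-1-yl]-5-methylhex-5-enal | O=C[C@H](CCC(C)=C)[C@@H](C=C)c1c(OC)cc(OC)c2ccc(=O)oc12 | intermediate
10 | (1R,2R)-2-(5,7-dimethoxy-2-oxo-2H-chromen-8-yl)-4-methylcyclohex-3-ene-1-carbaldehyde | O=C[C@@H]1CCC(C)=C[C@H]1c1c(OC)cc(OC)c2ccc(=O)oc12 | intermediate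
11 | potassium [(2R)-2-(5,7-dimethoxy-2-oxo-2H-chromen-8-yl)-4-methylcyclohex-3-en-1-ylidene]methanolate | [K+].[O-]C=C1CCC(C)=C[C@H]1c1c(OC)cc(OC)c2ccc(=O)oc12 | intermediate
12 | (1S,2S)-2-(5,7-dimethoxy-2-oxo-2H-chromen-8-yl)-1,4-dimethylcyclohex-3-ene-1-carbaldehyde | O=C[C@@]1(C)CCC(C)=C[C@H]1c1c(OC)cc(OC)c2ccc(=O)oc12 | intermediate
13 | 8-[(1R,6R)-6-ethenyl-3,6-dimethylcyclohex-2-en-1-yl]-5,7-dimethoxy-2H-chromen-2-one | C=C[C@@]1(C)CCC(C)=C[C@H]1c1c(OC)cc(OC)c2ccc(=O)oc12 | intermediate
14 | 8-iodo-5,7-dimethoxy-2H-chromen-2-one | COc1cc(OC)c2ccc(=O)oc2c1I | intermediate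
15 | 8-[(E)-2-[(1R,2R)-2-(5,7-dimethoxy-2-oxo-2H-chromen-8-yl)-1,4-dimethylcyclohex-3-en-1-yl]ethenyl]-5,7-dimethoxy-2H-chromen-2-one | COc1cc(OC)c2ccc(=O)oc2c1/C=C/[C@@]1(C)CCC(C)=C[C@H]1c1c(OC)cc(OC)c2ccc(=O)oc12 | target

**Step count and risks**

Total step count: 9. Longest linear sequence: 6 steps (1 → 3 → 4 → 10 → 12 → 13 → 15; steps 1, 2, 5, 6, 7, 9).

Steps most likely to fail:

Step 5. What may go wrong: erosion of regio- or enantiocontrol when the lactone-bearing carbinol is ionised, or deactivation of the ruthenium alkylidene by amine and phosphoramidite residues so that ring closure stalls. The fallback sets out from 3 and comes back at enolate 11, hence at 12; ring C is then built by cycloaddition. Aldehyde 3 is olefinated with 1-(triphenylphosphoranylidene)propan-2-one (toluene, 90 °C) to (E)-5,7-dimethoxy-8-(3-oxobut-1-en-1-yl)-2H-chromen-2-one F1. Methylenation (Ph3PCH3Br, KOtBu, THF, 0 °C) gives 5,7-dimethoxy-8-[(1E)-3-methylbuta-1,3-dien-1-yl]-2H-chromen-2-one F2. An imidazolidinone-catalysed Diels–Alder reaction of F2 with acrolein follows (5-benzyl-2,2,3-trimethylimidazolidin-4-one hydrochloride, the enantiomer that gives the (2R) centre, MeCN/H2O, rt); the 1-aryl and 3-methyl groups of the diene both direct the formyl-bearing carbon to the aryl-bearing terminus. After removal of any exo isomer this should give the endo adduct (1S,2R)-2-(5,7-dimethoxy-2-oxo-2H-chromen-8-yl)-4-methylcyclohex-3-ene-1-carbaldehyde F3, the C1 epimer of 10. Deprotonation of F3 under the conditions of step 6 gives the same enolate 11 and thus 12.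

Step 6. What may go wrong: O-methylation or aldol self-condensation of the aldehyde enolate, opening of the lactone by base followed by methylation of the phenoxide, or too small a facial bias. The fallback sets out from 6 and 4 and comes back at 12; the quaternary centre is made under catalyst control before the ring is closed. Ester 6 is methylated (LiN(i-Pr)2, THF, −78 °C; MeI) to ethyl 2,5-dimethylhex-5-enoate F4, which is reduced (i-Bu2AlH, CH2Cl2, −78 °C) to 2,5-dimethylhex-5-enal F5. F5 and 4 are joined by the iridium catalyst of step 5 together with a cinchona-derived primary amine (9-amino-9-deoxy-epi-quinine or its quinidine-derived pseudoenantiomer, Cl3CCO2H, ClCH2CH2Cl, 25 °C), the known variant for α-branched aldehydes. This should give (2S)-2-[(1S)-1-(5,7-dimethoxy-2-oxo-2H-chromen-8-yl)prop-2-en-1-yl]-2,5-dimethylhex-5-enal F6, the C2 epimer being removed by chromatography. Ring-closing metathesis of F6 (second-generation Grubbs catalyst (H2IMes)(PCy3)Cl2Ru=CHPh, CH2Cl2, 40 °C) gives 12.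

Step 9. What may go wrong: slow oxidative addition and olefin insertion with the doubly ortho-substituted aryl iodide, competing arylation of a pyranone olefin (ring B or E), and precipitation of palladium metal before conversion is complete. The fallback sets out from 12 and 3 and comes back at 15; steps 7 and 8 are then not needed. Aldehyde 3 is reduced (NaBH4, MeOH/THF, 0 °C) to 8-(hydroxymethyl)-5,7-dimethoxy-2H-chromen-2-one F7, which with P(OEt)3 and ZnI2 (toluene, reflux) gives diethyl [(5,7-dimethoxy-2-oxo-2H-chromen-8-yl)methyl]phosphonate F8. Horner–Wadsworth–Emmons olefination of 12 with the anion of F8 (NaN(SiMe3)2, THF, −78 °C to rt) should give 15 directly, the (E)-olefin being favoured for a benzylic phosphonate and an α-quaternary aldehyde.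

Further compounds
F1 | step 5 | (E)-5,7-dimethoxy-8-(3-oxobut-1-en-1-yl)-2H-chromen-2-one | CC(=O)/C=C/c1c(OC)cc(OC)c2ccc(=O)oc12
F2 | step 5 | 5,7-dimethoxy-8-[(1E)-3-methylbuta-1,3-dien-1-yl]-2H-chromen-2-one | C=C(C)/C=C/c1c(OC)cc(OC)c2ccc(=O)oc12
F3 | step 5 | (1S,2R)-2-(5,7-dimethoxy-2-oxo-2H-chromen-8-yl)-4-methylcyclohex-3-ene-1-carbaldehyde | O=C[C@H]1CCC(C)=C[C@H]1c1c(OC)cc(OC)c2ccc(=O)oc12
F4 | step 6 | ethyl 2,5-dimethylhex-5-enoate (racemic) | CCOC(=O)C(C)CCC(C)=C
F5 | step 6 | 2,5-dimethylhex-5-enal (racemic) | O=CC(C)CCC(C)=C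
F6 | step 6 | (2S)-2-[(1S)-1-(5,7-dimethoxy-2-oxo-2H-chromen-8-yl)prop-2-en-1-yl]-2,5-dimethylhex-5-enal | O=C[C@@](C)(CCC(C)=C)[C@@H](C=C)c1c(OC)cc(OC)c2ccc(=O)oc12
F7 | step 9 | 8-(hydroxymethyl)-5,7-dimethoxy-2H-chromen-2-one | OCc1c(OC)cc(OC)c2ccc(=O)oc12
F8 | step 9 | diethyl [(5,7-dimethoxy-2-oxo-2H-chromen-8-yl)methyl]phosphonate | CCOP(=O)(Cc1c(OC)cc(OC)c2ccc(=O)oc12)OCC
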